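## Retrosynthetic overview

1. Azaphilone D ⇐ allylic oxidation of its side-chain alcohol. The C8–O ester and C7–OH ⇐ one acid-triggered event in which the hydroxybutanoyl unit, already tethered at C1, opens a 7,8-epoxide from the face opposite the epoxide oxygen.
2. 7,8-Epoxide ⇐ 8a-OH-directed epoxidation, after opening a seven-membered lactone that ties O8a to the C1 acetal of a pyrano-fused para-quinol.
3. That tricycle ⇐ para-quinol carrying a Seebach 1,3-dioxan-4-one at C1. C8a–O is the key bond, made by anodic dearomatisation of the phenol under control of the acetal centre; base then relays the acyl group to O8a and closes the pyran ring by oxa-Michael addition to the ynone.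
4. Dioxanone ⇐ (R)-3-hydroxybutanoic acid (the only purchased stereocentre, which ends up as the C8 ester) + alkynyl benzaldehyde ⇐ Sonogashira coupling of a bromobenzaldehyde with (E)-pent-2-en-4-yn-1-ol.
5. Ring order: benzene ring (bought) → dioxanone (temporary) → dearomatised carbocycle → pyran ring plus temporary lactone → epoxide → final lactol.

Assumptions: bromoaldehyde 1 is a catalogue compound; the C1 lactol configuration in the target SMILES (1-OH trans to 8a-OH) is the thermodynamic anomer and equilibrates under the acid of step 5.

Atom labels C1–C8a and O2 follow the isochromene numbering of the target throughout.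

## Route

Step 1
Reactants: 1 2-bromo-4-hydroxy-5-methylbenzaldehyde; 2 (E)-pent-2-en-4-yn-1-ol
Product: 3 4-hydroxy-2-[(E)-5-hydroxypent-3-en-1-ynyl]-5-methylbenzaldehyde
Conditions: Pd(PPh3)2Cl2 (3 mol %), CuI (5 mol %), Et3N/THF 1:1, 50 °C
Reagents that add atoms: none
Why: Sonogashira coupling of the aryl bromide (activated by the ortho formyl group) with the terminal enyne tolerates the free phenol and alcohol, forms no stereocentre and keeps the E alkene.

Step 2
Reactants: 3 4-hydroxy-2-[(E)-5-hydroxypent-3-en-1-ynyl]-5-methylbenzaldehyde; 4 (R)-3-hydroxybutanoic acid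
Product: 5 (2R,6R)-2-{4-hydroxy-2-[(E)-5-hydroxypent-3-en-1-ynyl]-5-methylphenyl}-6-methyl-1,3-dioxan-4-one (cis)
Conditions: PPTS (10 mol %), CH2Cl2, reflux through 4 Å MS (Soxhlet); crystallise
Reagents that add atoms: none
Why: Reversible acid-catalysed acetalisation of the aldehyde by the β-hydroxy acid (Seebach 1,3-dioxan-4-one formation) under thermodynamic control puts aryl and methyl both equatorial, so the purchased (R) centre fixes the new acetal centre as (2R).

Step 3
Reactants: 5 (2R,6R)-dioxanone phenol
Product: 8 tricyclic lactone acetal, via para-quinol dioxanone 6 (not isolated), via spiro hemiacetal lactone 7 (not isolated)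
Conditions: graphite anode, Pt cathode, undivided cell, LiClO4 (0.1 M), 2,6-lutidine (1 equiv), MeCN/H2O 4:1, 5 mA cm–2, 2.2 F mol–1, 0 °C; extract and dry; then DBU (0.2 equiv), dry MeCN, 0 °C to rt; chromatography removes the minor C8a epimer
Reagents that add atoms: water, O
Why: Proposed new method: two-electron anodic oxidation of a para-substituted phenol with capture of water at the para carbon is the classical electrochemical para-quinol synthesis, run here for the first time beside a Seebach acetal so that the acetal centre sets C8a: with the acetal C–H eclipsing the ortho alkynyl group (allylic 1,3-strain), water should enter anti to the electron-poor acyloxy C–O bond and syn to the Lewis-basic ring ether oxygen (polar Felkin–Anh approach, hydrogen-bond delivery), giving 6 with C8a as in the target; DBU then lets the new tertiary alkoxide take the acyl group from the acylal through a five-membered transition state (7), and the released hemiacetal oxygen closes the pyran ring by 6-endo oxa-Michael addition to the ynone, locking the product as 8 (its C1 configuration is erased in step 5); closest known reactions are anodic or PhI(OAc)2 para-hydroxylation of phenols and 1,2-induction by α-alkoxy stereocentres.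

Step 4
Reactants: 8 tricyclic lactone acetal
Product: 10 epoxy acetal acid, via dienone acetal acid 9 (not isolated)
Conditions: LiOH (2.2 equiv), THF/H2O 3:1, 0 °C; then 30% H2O2 (1.5 equiv), 0 °C; aq. HCl to pH 4
Reagents that add atoms: lithium hydroxide, [Li+].[OH-]; hydrogen peroxide, OO
Why: Saponification opens the tertiary-alkyl lactone and frees the 8a-hydroxyl while the acid stays tethered through the base-stable C1 acetal, and hydroperoxide then adds to C8 of the only reactive enone (Weitz–Scheffer epoxidation) guided by hydrogen bonding to the 8a-OH, so the epoxide oxygen (the future C7–O bond) lies cis to the 8a-hydroxyl.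

Step 5
Reactants: 10 epoxy acetal acid
Product: 14 azaphilone D side-chain alcohol, via ring-opened dioxanone 11 (not isolated), via anomeric ester epoxide 12 (not isolated), via bridged dioxanylium ion 13 (not isolated)
Conditions: TsOH·H2O (20 mol %), CH2Cl2, H2O (3 equiv), 0 °C to rt
Reagents that add atoms: water, O
Why: Proposed new method: under acid the C1 acetal exchanges its ligands (the tethered carboxyl closes onto C1 to give the Seebach-type acylal 11, and return of the vinylogous-acid oxygen with loss of the side-chain alkoxy oxygen gives the anomeric ester 12); only the epimer of 12 with the acyloxy group trans to the 8a-hydroxyl can react on, its carbonyl oxygen opening the protonated epoxide at C8 from the face opposite the epoxide oxygen through the six-membered dioxanylium ion 13 (inversion at C8 sets 8R, the C7–O bond is retained as 7S), which drains the equilibria; water then collapses 13 to the more stable, non-anomeric C8 ester with the lactol in its thermodynamic configuration; closest known reactions are anchimeric (acyloxonium) opening of epoxides by neighbouring esters, the epoxy ester to ortho ester rearrangement and acyl migration of anomeric esters.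

Step 6
Reactants: 14 azaphilone D side-chain alcohol
Product: 15 azaphilone D
Conditions: MnO2 (15 equiv), CH2Cl2, rt
Reagents that add atoms: none
Why: MnO2 oxidises only the primary allylic alcohol (allylic oxidation), leaving the saturated secondary alcohol, the tertiary alcohols and the non-allylic lactol untouched, the E alkene intact and every stereocentre unchanged.

## Compound list

1 | 2-bromo-4-hydroxy-5-methylbenzaldehyde | O=Cc1cc(C)c(O)cc1Br | starting material
2 | (E)-pent-2-en-4-yn-1-ol | C#C/C=C/CO | starting material
3 | 4-hydroxy-2-[(E)-5-hydroxypent-3-en-1-ynyl]-5-methylbenzaldehyde | O=Cc1cc(C)c(O)cc1C#C/C=C/CO | intermediate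
4 | (R)-3-hydroxybutanoic acid | C[C@@H](O)CC(=O)O | starting material
5 | (2R,6R)-2-{4-hydroxy-2-[(E)-5-hydroxypent-3-en-1-ynyl]-5-methylphenyl}-6-methyl-1,3-dioxan-4-one (cis) | C[C@@H]1CC(=O)O[C@@H](O1)c2cc(C)c(O)cc2C#C/C=C/CO | intermediate
6 | para-quinol dioxanone: (2R,6R)-2-{(1R)-1-hydroxy-2-[(E)-5-hydroxypent-3-en-1-ynyl]-5-methyl-4-oxocyclohexa-2,5-dien-1-yl}-6-methyl-1,3-dioxan-4-one | C[C@@H]1CC(=O)O[C@@H](O1)[C@@]2(O)C=C(C)C(=O)C=C2C#C/C=C/CO | intermediate
7 | spiro hemiacetal lactone: O8a acylated by the side-chain carboxyl, C1 a cyclic hemiacetal (seven-membered 1,4-dioxepan-5-one spiro at C8a, C1 epimers interconvert), ynone intact | C[C@@H]1CC(=O)O[C@]2(C(O)O1)C=C(C)C(=O)C=C2C#C/C=C/CO | intermediate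
8 | tricyclic lactone acetal: 3-[(E)-3-hydroxyprop-1-enyl]-7-methyl-1H-isochromen-6(8aH)-one core bridged by the lactone O8a–C(=O)–CH2–CH(CH3)–O–C1 (R at the methyl-bearing carbon; O1 and O8a cis) | C[C@@H]1CC(=O)O[C@]23C=C(C)C(=O)C=C2C=C(/C=C/CO)O[C@@H]3O1 | intermediate
9 | dienone acetal acid: (3R)-3-{[8a-hydroxy-3-((E)-3-hydroxyprop-1-enyl)-7-methyl-6-oxo-6,8a-dihydro-1H-isochromen-1-yl]oxy}butanoic acid (C1–O cis to 8a-OH; lithium salt in the flask) | C[C@H](CC(=O)O)O[C@H]1OC(/C=C/CO)=CC2=CC(=O)C(C)=C[C@]12O | intermediate
10 | epoxy acetal acid: 7,8-epoxide of 9, epoxide oxygen cis to 8a-OH | C[C@H](CC(=O)O)O[C@H]1OC(/C=C/CO)=CC2=CC(=O)[C@@]3(C)O[C@H]3[C@]12O | intermediate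
11 | ring-opened dioxanone: (2R,6R)-6-methyl-4-oxo-1,3-dioxan-2-yl group on C8a of the 7,8-epoxy-8a-hydroxy cyclohexenone, side chain as CH2–CO–CH=CH–CH2OH (E) | C[C@@H]1CC(=O)O[C@@H](O1)[C@@]2(O)[C@@H]3O[C@]3(C)C(=O)C=C2CC(=O)/C=C/CO | intermediate
12 | anomeric ester epoxide: 1-O-[(R)-3-hydroxybutanoyl] ester of the 7,8-epoxy lactol, acyloxy trans to 8a-OH | C[C@@H](O)CC(=O)O[C@@H]1OC(/C=C/CO)=CC2=CC(=O)[C@@]3(C)O[C@H]3[C@]12O | intermediate
13 | bridged dioxanylium ion: 2-[(R)-2-hydroxypropyl]-1,3-dioxan-2-ylium spanning O1 and O8, free 7-OH and 8a-OH | C[C@@H](O)CC1=[O+][C@H]2[C@](C)(O)C(=O)C=C3C=C(/C=C/CO)O[C@@H](O1)[C@@]23O | intermediate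
14 | azaphilone D side-chain alcohol: (1R,7S,8R,8aS)-1,7,8a-trihydroxy-3-[(E)-3-hydroxyprop-1-enyl]-7-methyl-6-oxo-1,7,8,8a-tetrahydro-6H-isochromen-8-yl (R)-3-hydroxybutanoate | C[C@@H](O)CC(=O)O[C@@H]1[C@@]2(O)C(=CC(=O)[C@@]1(C)O)C=C(/C=C/CO)O[C@H]2O | intermediate
15 | azaphilone D: (1R,7S,8R,8aS)-1,7,8a-trihydroxy-7-methyl-6-oxo-3-[(E)-3-oxoprop-1-enyl]-1,7,8,8a-tetrahydro-6H-isochromen-8-yl (R)-3-hydroxybutanoate | C[C@@H](O)CC(=O)O[C@@H]1[C@@]2(O)C(=CC(=O)[C@@]1(C)O)C=C(/C=C/C=O)O[C@H]2O | target

## Step count and risks

Total steps: 6. Longest linear sequence: 6 steps (1 → 3 → 5 → 8 → 10 → 14 → 15).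

The three steps most likely to fail:

**Step 3 (proposed new step).** The risks are a low face selectivity from the exocyclic acetal, loss of the acetal C–H or ortho attack instead of para hydroxylation, and acyl migration before work-up. Fallback with known chemistry: setting out from 5, the para-quinol is made by the standard hypervalent-iodine oxidative dearomatisation of para-substituted phenols (PhI(OAc)2, MeCN/H2O, 0 °C), which rejoins the route at 6; the same DBU treatment then gives 8. Should the acetal induce little selectivity under either oxidant, the two C8a epimers of 8 are diastereomers and are separated by crystallisation or chromatography. This fallback makes no compound outside the list (F0).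

**Step 4.** The risks are hydroxide attack on the vinylogous ester and epoxidation before the lactone has opened, which would lose the directing 8a-OH. Fallback: setting out from 8, K2CO3 in MeOH opens the lactone by transesterification to the hydroxy methyl ester F1; anhydrous t-BuOOH/DBU then gives the 8a-OH-directed Weitz–Scheffer product, the epoxy methyl ester F2; Me3SnOH in 1,2-dichloroethane at 60 °C cleaves the methyl ester and rejoins the route at 10.

**Step 5 (proposed new step).** The risks are that the acetal-to-acylal exchange is too slow, that the acetal simply hydrolyses, or that the epoxy ketone rearranges under acid. Fallback with known chemistry: setting out from 10, aqueous HClO4 in THF opens the epoxide at C8 (trans-diaxial attack of water) and hydrolyses the C1 acetal, giving the deacylated lactol pentaol F3 and free acid 4, which is recovered. MnO2 in CH2Cl2 oxidises the allylic alcohol to the deacylated enal F4. Carbodiimide esterification (EDC, DMAP cat., CH2Cl2, slow addition of the recovered 4) acylates the only secondary alcohol, any anomeric ester migrating from O1 to O8, and rejoins the route at 15, so step 6 is not needed.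

## Further compounds

F0 | step 3 | none | none
F1 | step 4 | hydroxy methyl ester (methyl ester of 9) | C[C@H](CC(=O)OC)O[C@H]1OC(/C=C/CO)=CC2=CC(=O)C(C)=C[C@]12O
F2 | step 4 | epoxy methyl ester (methyl ester of 10) | C[C@H](CC(=O)OC)O[C@H]1OC(/C=C/CO)=CC2=CC(=O)[C@@]3(C)O[C@H]3[C@]12O
F3 | step 5 | deacylated lactol pentaol (14 without the ester) | O[C@@H]1[C@@]2(O)C(=CC(=O)[C@@]1(C)O)C=C(/C=C/CO)O[C@H]2O
F4 | step 5 | deacylated enal (15 without the ester) | O[C@@H]1[C@@]2(O)C(=CC(=O)[C@@]1(C)O)C=C(/C=C/C=O)O[C@H]2O
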